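**Plan**

1. Ring numbering: O1, C2 (lactone C=O), C3 (side chain), C4 (Br), C5 (=CHI). The C3=C4 double bond carries on each side a ring carbon bonded to O1 (C2 and C5). Once C5=CHI is read as C5=O, this is a maleic anhydride, i.e. an alkyne plus two CO plus one oxygen.
2. Retrosynthesis: cut O–Si; C5=CHI ⇒ C5=CH2 ⇒ C5=O (anhydride); C4–Br ⇒ C4–H; then cut C2–C3 and C4–C5 together ⇒ TIPS-protected (R)-hex-1-yn-3-ol + 2 CO + H2O; the alkynol ⇒ silyl ynone ⇒ bis(trimethylsilyl)acetylene + butanoyl chloride.
3. Forward: the chain first (steps 1–4), then the only ring in one four-component oxidative dicarbonylation (step 5), bromine at C4 (step 6), mono-methylenation of the C5 carbonyl (step 7), iodination of the methylidene (step 8), desilylation (step 9).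
4. Stereochemistry: the (R)-carbinol comes from Noyori transfer hydrogenation of the ynone (step 2) and is carried unchanged. The (Z)-iodoalkene comes from the elimination in step 8, where iodine avoids the C4 bromine.

Key step: step 5

**Step 1**
Reactants: 1 bis(trimethylsilyl)acetylene; 2 butanoyl chloride
Product: 3 1-(trimethylsilyl)hex-1-yn-3-one
Conditions: AlCl3 (1.05 equiv), CH2Cl2, 0 °C
Reagents that add atoms: none
Why: Friedel–Crafts-type acylative ipso-desilylation of a silylalkyne: the acylium ion attacks the silicon-bearing alkyne carbon (β-silyl cation) and loss of Me3SiCl gives the ynone, while the second silyl group caps the alkyne terminus.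

**Step 2**
Reactants: 3 1-(trimethylsilyl)hex-1-yn-3-one
Product: 4 (3R)-1-(trimethylsilyl)hex-1-yn-3-ol
Conditions: Ru[(R,R)-TsDPEN](p-cymene) (0.5 mol %), i-PrOH, rt
Reagents that add atoms: none
Why: Noyori asymmetric transfer hydrogenation of an α,β-acetylenic ketone; the alkynyl group takes the place of the aryl group in the six-membered hydride/proton transfer transition state, so the (R,R)-diamine ligand should deliver hydride to the face that gives the (R)-propargylic alcohol.

**Step 3**
Reactants: 4 (3R)-1-(trimethylsilyl)hex-1-yn-3-ol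
Product: 5 tri(propan-2-yl){[(3R)-1-(trimethylsilyl)hex-1-yn-3-yl]oxy}silane
Conditions: TIPSOTf, 2,6-lutidine, CH2Cl2, 0 °C
Reagents that add atoms: triisopropylsilyl trifluoromethanesulfonate, CC(C)[Si](C(C)C)(C(C)C)OS(=O)(=O)C(F)(F)F
Why: O-silylation of a secondary alcohol with a silyl triflate and a hindered pyridine base; the bulky, acid-robust TIPS ether is chosen to survive HI traces in step 5, to resist β-oxygen elimination there, and to shield the neighbouring carbonyl in step 7.

**Step 4**
Reactants: 5 tri(propan-2-yl){[(3R)-1-(trimethylsilyl)hex-1-yn-3-yl]oxy}silane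
Product: 6 [(3R)-hex-1-yn-3-yloxy]tri(propan-2-yl)silane
Conditions: K2CO3 (0.2 equiv), MeOH, rt
Reagents that add atoms: none
Why: Base-catalysed methanolysis (protodesilylation) of the alkynyl C–Si bond, which is far more labile than the hindered Si–O bond of the TIPS ether, frees the terminal alkyne needed for step 5.

**Step 5**
Reactants: 6 [(3R)-hex-1-yn-3-yloxy]tri(propan-2-yl)silane
Product: 7 3-[(1R)-1-{[tri(propan-2-yl)silyl]oxy}butyl]furan-2,5-dione
Conditions: PdI2 (1 mol %), KI (10 mol %), CO/air 4:1 (20 atm), 1,4-dioxane, H2O (2 equiv), 70 °C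
Reagents that add atoms: carbon monoxide, [C-]#[O+] (two molecules); water, O (the ring oxygen)
Why: Oxidative dicarbonylation of an alk-1-yne, a four-component union of 6, two CO and water: an I–Pd–CO2H species formed from PdI2, CO and water adds syn across the triple bond, CO inserts into the vinyl–palladium bond, and the cis carboxyl oxygen captures the acylpalladium, releasing zerovalent palladium that air reoxidises through HI/I2. The closest known reaction type is exactly this PdI2/KI-catalysed conversion of terminal alkynes into substituted maleic anhydrides, applied here to an α-silyloxy alkyne. The oxolane-2,5-dione ring closes by 5-exo-trig O-acylation at the acylpalladium carbon, which is possible only because syn insertion places the two new carbonyl carbons cis on the double bond. No stereocenter is formed, and the carbinol center is untouched because it has no acidic or labile bond under these near-neutral conditions. The step needs cis-dicarbonylation over mono-carbonylation or fumarate formation, secured by syn insertion and CO pressure, and it needs suppression of β-oxygen elimination to an allene from the vinylpalladium intermediate, secured by the poor leaving ability of the bulky silyl ether; regiochemistry is no issue because both alkyne carbons receive CO.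

**Step 6**
Reactants: 7 3-[(1R)-1-{[tri(propan-2-yl)silyl]oxy}butyl]furan-2,5-dione
Product: 9 3-bromo-4-[(1R)-1-{[tri(propan-2-yl)silyl]oxy}butyl]furan-2,5-dione, via dibromosuccinic anhydride 8 (not isolated)
Conditions: Br2, CHCl3, 45 °C, dark; then Et3N, 0 °C
Reagents that add atoms: bromine, BrBr
Why: Bromination–dehydrobromination of an alkylmaleic anhydride (the way bromomaleic anhydrides and bromomaleimides are made): Br2 adds across the ring double bond and Et3N removes the acidic hydrogen α to the carbonyl with loss of the tertiary bromide (E1cB), leaving bromine on the carbon that carried hydrogen.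

**Step 7**
Reactants: 9 3-bromo-4-[(1R)-1-{[tri(propan-2-yl)silyl]oxy}butyl]furan-2,5-dione
Product: 10 4-bromo-5-methylidene-3-[(1R)-1-{[tri(propan-2-yl)silyl]oxy}butyl]furan-2(5H)-one
Conditions: Cp2TiMe2 (1.1 equiv), toluene, 65 °C, dark
Reagents that add atoms: dimethyltitanocene (Cp2TiMe2), C[Ti](C)(C1C=CC=C1)C1C=CC=C1
Why: Petasis methylenation of a cyclic anhydride to an enol lactone via Cp2Ti=CH2 and an oxatitanacyclobutane; the carbonyl next to the bromine-bearing carbon should react because the other one is shielded by the branched silyloxybutyl group and deactivated by vinylogous donation from bromine.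

**Step 8**
Reactants: 10 4-bromo-5-methylidene-3-[(1R)-1-{[tri(propan-2-yl)silyl]oxy}butyl]furan-2(5H)-one
Product: 12 (5Z)-4-bromo-5-(iodomethylidene)-3-[(1R)-1-{[tri(propan-2-yl)silyl]oxy}butyl]furan-2(5H)-one, via chloro iodide 11 (not isolated)
Conditions: ICl, CH2Cl2, −78 to 0 °C; then i-Pr2NEt, 0 °C
Reagents that add atoms: iodine monochloride, ClI
Why: Halogenation–dehydrohalogenation of a 5-methylidenefuranone (the reaction type used with Br2 for bromomethylidene furanones of this family): the iodine electrophile adds to the terminal CH2 and chloride to C5, then base-induced anti loss of HCl gives the vinyl iodide, with Z geometry (iodine syn to O1) expected because iodine avoids the C4 bromine in both the elimination conformer and the product.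

**Step 9**
Reactants: 12 (5Z)-4-bromo-5-(iodomethylidene)-3-[(1R)-1-{[tri(propan-2-yl)silyl]oxy}butyl]furan-2(5H)-one
Product: 13 (5Z)-4-bromo-3-[(1R)-1-hydroxybutyl]-5-(iodomethylidene)furan-2(5H)-one
Conditions: HF·pyridine, THF, 0 °C to rt
Reagents that add atoms: none
Why: Fluoride-driven silyl ether cleavage (Si–F bond formation) under mildly acidic, non-basic conditions that should leave the electrophilic bromo-iodo dienyl lactone and the carbinol stereocenter untouched.

**Compound list**

1 | bis(trimethylsilyl)acetylene | C[Si](C)(C)C#C[Si](C)(C)C | starting material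
2 | butanoyl chloride | CCCC(=O)Cl | starting material
3 | 1-(trimethylsilyl)hex-1-yn-3-one | CCCC(=O)C#C[Si](C)(C)C | intermediate
4 | (3R)-1-(trimethylsilyl)hex-1-yn-3-ol | CCC[C@@H](O)C#C[Si](C)(C)C | intermediate
5 | tri(propan-2-yl){[(3R)-1-(trimethylsilyl)hex-1-yn-3-yl]oxy}silane | CCC[C@@H](O[Si](C(C)C)(C(C)C)C(C)C)C#C[Si](C)(C)C | intermediate
6 | [(3R)-hex-1-yn-3-yloxy]tri(propan-2-yl)silane | CCC[C@@H](O[Si](C(C)C)(C(C)C)C(C)C)C#C | intermediate
7 | 3-[(1R)-1-{[tri(propan-2-yl)silyl]oxy}butyl]furan-2,5-dione | CCC[C@@H](O[Si](C(C)C)(C(C)C)C(C)C)C1=CC(=O)OC1=O | intermediate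
8 | 3,4-dibromo-3-[(1R)-1-{[tri(propan-2-yl)silyl]oxy}butyl]oxolane-2,5-dione (ring stereocenters not defined; not isolated) | CCC[C@@H](O[Si](C(C)C)(C(C)C)C(C)C)C1(Br)C(Br)C(=O)OC1=O | intermediate
9 | 3-bromo-4-[(1R)-1-{[tri(propan-2-yl)silyl]oxy}butyl]furan-2,5-dione | CCC[C@@H](O[Si](C(C)C)(C(C)C)C(C)C)C1=C(Br)C(=O)OC1=O | intermediate
10 | 4-bromo-5-methylidene-3-[(1R)-1-{[tri(propan-2-yl)silyl]oxy}butyl]furan-2(5H)-one | CCC[C@@H](O[Si](C(C)C)(C(C)C)C(C)C)C1=C(Br)C(=C)OC1=O | intermediate
11 | 4-bromo-5-chloro-5-(iodomethyl)-3-[(1R)-1-{[tri(propan-2-yl)silyl]oxy}butyl]furan-2(5H)-one (C5 not defined; not isolated) | CCC[C@@H](O[Si](C(C)C)(C(C)C)C(C)C)C1=C(Br)C(Cl)(CI)OC1=O | intermediate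
12 | (5Z)-4-bromo-5-(iodomethylidene)-3-[(1R)-1-{[tri(propan-2-yl)silyl]oxy}butyl]furan-2(5H)-one | CCC[C@@H](O[Si](C(C)C)(C(C)C)C(C)C)C1=C(Br)/C(=C/I)OC1=O | intermediate
13 | (5Z)-4-bromo-3-[(1R)-1-hydroxybutyl]-5-(iodomethylidene)furan-2(5H)-one | CCC[C@@H](O)C1=C(Br)/C(=C/I)OC1=O | target

**Totals**

Total step count: 9. Longest linear sequence: 9 steps (1 and 2 to 13).

**Steps most likely to fail**

Step 5. The vinylpalladium intermediate may lose the β-silyloxy group (allene formation), or the sequence may stop after one carbonylation. The fallback sets out from 6 and comes back at 7, building the two ring C–C bonds in separate known steps. Deprotonation of 6 (n-BuLi, THF, −78 °C) and trapping with CO2 should give (4R)-4-{[tri(propan-2-yl)silyl]oxy}hept-2-ynoic acid F1. Anti hydroiodination (NaI, AcOH, 70 °C) should give (2Z,4R)-3-iodo-4-{[tri(propan-2-yl)silyl]oxy}hept-2-enoic acid F2, with iodine cis to the carboxyl group. Carbonylation of the vinyl iodide with Pd(PPh3)4, CO (1 atm) and Et3N in THF, with capture of the acylpalladium by the cis carboxyl group, should close the anhydride 7.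

Step 6. Addition of bromine to the hindered, electron-poor ring double bond may be sluggish, and radical hydrogen abstraction at the carbinol C–H would erode the stereocenter. The fallback sets out from 6 and comes back at 9, bringing bromine in before the ring exists. The ynoic acid F1 described above is treated with Br2 (CH2Cl2, 0 °C) to give, by anti addition, (2E,4R)-2,3-dibromo-4-{[tri(propan-2-yl)silyl]oxy}hept-2-enoic acid F3. Selective oxidative addition of zerovalent palladium into the β C–Br bond (Pd(PPh3)4, CO, Et3N, THF, 50 °C), CO insertion and capture by the cis carboxyl group should give the bromo anhydride 9.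

Step 7. The titanium methylidene may discriminate poorly between the two anhydride carbonyls or methylenate twice, and the diene lactone may polymerise at 65 °C. The fallback sets out from 9 and comes back at 10, replacing the carbene olefination by polar addition and dehydration. MeMgBr (THF, −78 °C) should add to the carbonyl next to the C–Br carbon to give the lactol 4-bromo-5-hydroxy-5-methyl-3-[(1R)-1-{[tri(propan-2-yl)silyl]oxy}butyl]furan-2(5H)-one F4. Dehydration with P2O5 (CH2Cl2, rt), the classical entry to 5-methylidene furanones, should then give 10.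

**Further compounds**

F1 | step 5 | (4R)-4-{[tri(propan-2-yl)silyl]oxy}hept-2-ynoic acid | CCC[C@@H](O[Si](C(C)C)(C(C)C)C(C)C)C#CC(=O)O
F2 | step 5 | (2Z,4R)-3-iodo-4-{[tri(propan-2-yl)silyl]oxy}hept-2-enoic acid | CCC[C@@H](O[Si](C(C)C)(C(C)C)C(C)C)/C(I)=C/C(=O)O
F3 | step 6 | (2E,4R)-2,3-dibromo-4-{[tri(propan-2-yl)silyl]oxy}hept-2-enoic acid | CCC[C@@H](O[Si](C(C)C)(C(C)C)C(C)C)/C(Br)=C(\Br)C(=O)O
F4 | step 7 | 4-bromo-5-hydroxy-5-methyl-3-[(1R)-1-{[tri(propan-2-yl)silyl]oxy}butyl]furan-2(5H)-one (C5 epimers) | CCC[C@@H](O[Si](C(C)C)(C(C)C)C(C)C)C1=C(Br)C(C)(O)OC1=O
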